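**Retrosynthetic overview**
1. Structural feature: in ring C the carbonyl carbon C4 is bonded to C4a of ring A. C4a lies between C8a (which carries O1) and C5 (which carries an oxygen). An aryl anion at C4a, tied through O1–C2–C3 to an acyl group at C4, can therefore close ring C by forming C4–C4a.
2. Last skeletal bond, C4–C4a: iodine–magnesium exchange at C4a, then intramolecular acylation by a Weinreb amide. The position of the iodine fixes the 8-prenyl (not 6-prenyl) pattern.
3. O1–C2: Mitsunobu inversion of an (R)-benzylic carbinol by a 2-iodo-6-prenylphenol. An electron-withdrawing 4′-O-Boc group restrains benzylic ionisation.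
4. Fragments: vanillic acid gives the (R)-β-hydroxy Weinreb amide by crossed Claisen condensation and RuCl2[(S)-BINAP] hydrogenation. The amide is in place before the reduction, so no metal amide ever meets the carbonate, the iodide or the β-aryloxy unit. Phloroglucinol gives the phenol by bis-MOM protection, ortho-iodination (before any alkene is present) and ortho-C-prenylation.
5. Ring order: rings A and B are bought. Ring C is the only ring formed (step 8). One acidic unmasking ends the route.

Key step: step 8

Assumption: the single stereocentre of the target SMILES is C2 with S configuration, the usual one of natural flavanones; all four starting materials are catalogue chemicals.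

**Route**

Step 1
Reactants: 1 vanillic acid (4-hydroxy-3-methoxybenzoic acid)
Product: 2 4-[(tert-butoxycarbonyl)oxy]-3-methoxybenzoic acid
Conditions: Boc2O (1.1 equiv), NaOH (2.0 equiv), THF/H2O, 0 °C → rt; then cold 1 M HCl to pH 3
Reagents that add atoms: di-tert-butyl dicarbonate, CC(C)(C)OC(=O)OC(=O)OC(C)(C)C
Why: Under Schotten–Baumann-type conditions the phenoxide is acylated to the aryl tert-butyl carbonate while any mixed anhydride formed at the carboxylate is hydrolysed back, and the electron-withdrawing carbonate is wanted later to restrain ionisation at the benzylic carbon.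

Step 2
Reactants: 2 4-[(tert-butoxycarbonyl)oxy]-3-methoxybenzoic acid; 3 N-methoxy-N-methylacetamide
Product: 5 tert-butyl 2-methoxy-4-{3-[methoxy(methyl)amino]-3-oxopropanoyl}phenyl carbonate (β-keto Weinreb amide), via acyl imidazolide 4 (not isolated)
Conditions: CDI (1.05 equiv), THF, 0 °C → rt, 45 min; then added to the lithium enolate from 3 (3.1 equiv) and LiN(i-Pr)2 (3.1 equiv), THF, −78 °C; aq NH4Cl
Reagents that add atoms: none
Why: Crossed Claisen condensation in which the acyl imidazolide is far more electrophilic than the hindered tert-butyl aryl carbonate, so that at −78 °C the amide enolate is C-acylated there, the extra equivalents of enolate being used up by the imidazole N–H and by the acidic β-keto amide product.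

Step 3
Reactants: 5 β-keto Weinreb amide
Product: 6 tert-butyl 4-{(1R)-1-hydroxy-3-[methoxy(methyl)amino]-3-oxopropyl}-2-methoxyphenyl carbonate ((R)-β-hydroxy Weinreb amide)
Conditions: RuCl2[(S)-BINAP] (1 mol %), H2 (30 bar), EtOH/CH2Cl2, 50 °C; recrystallisation
Reagents that add atoms: none
Why: Noyori asymmetric hydrogenation in which the β-keto amide binds ruthenium through both carbonyl oxygens and the (S)-BINAP complex, which turns aroylacetic acid derivatives into (R)-carbinols, delivers hydride to one ketone face and so sets the future C2 as R, while the N–O bond and the aryl carbonate are not reduced and crystallisation should remove the residual minor enantiomer.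

Step 4
Reactants: 7 phloroglucinol (benzene-1,3,5-triol)
Product: 8 3,5-bis(methoxymethoxy)phenol
Conditions: MOMCl (2.0 equiv), i-Pr2NEt (2.2 equiv), DMF/CH2Cl2, 0 °C → rt; chromatography
Reagents that add atoms: chloromethyl methyl ether, COCCl
Why: Williamson-type O-alkylation with two equivalents of MOMCl is statistical on the threefold-symmetric triol, but the mono-, bis- and tris-ethers differ by one free hydroxyl each, so that they should separate easily on silica and the unwanted ones can be recycled.

Step 5
Reactants: 8 3,5-bis(methoxymethoxy)phenol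
Product: 9 2-iodo-3,5-bis(methoxymethoxy)phenol
Conditions: NIS (1.0 equiv, slow addition), CH2Cl2, −20 → 0 °C, dark
Reagents that add atoms: N-iodosuccinimide, O=C1CCC(=O)N1I
Why: Electrophilic aromatic iodination in which the two equivalent carbons ortho to the free hydroxyl, each flanked by OH and one OMOM, are less crowded than the carbon between the two OMOM groups and should take the large iodine, and the step is placed before the alkene is present so that no iodoetherification can compete.

Step 6
Reactants: 9 2-iodo-3,5-bis(methoxymethoxy)phenol; 10 prenyl bromide (1-bromo-3-methylbut-2-ene)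
Product: 12 2-iodo-3,5-bis(methoxymethoxy)-6-(3-methylbut-2-en-1-yl)phenol, via sodium phenoxide 11 (not isolated)
Conditions: NaH (1.05 equiv), toluene, 0 °C; then 10 (1.1 equiv), 0 °C → rt
Reagents that add atoms: none
Why: Ortho-C-allylation of a tight sodium phenoxide ion pair in a non-polar solvent, where the oxygen is shielded by aggregation and the cation assists departure of bromide next to the ring, so that SN2 attack of the very electron-rich ring at the primary carbon of 10 takes place at the only free ortho carbon (C6).

Step 7
Reactants: 6 (R)-β-hydroxy Weinreb amide; 12 2-iodo-3,5-bis(methoxymethoxy)-6-(3-methylbut-2-en-1-yl)phenol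
Product: 14 tert-butyl 4-{(1S)-1-[2-iodo-3,5-bis(methoxymethoxy)-6-(3-methylbut-2-en-1-yl)phenoxy]-3-[methoxy(methyl)amino]-3-oxopropyl}-2-methoxyphenyl carbonate, via alkoxyphosphonium aryloxide 13 (not isolated)
Conditions: PPh3 (1.5 equiv), DIAD (1.5 equiv, slow addition), toluene (0.5 M), 0 °C → rt
Reagents that add atoms: none
Why: Mitsunobu etherification in which the phenoxide of 12 displaces Ph3P=O from the alkoxyphosphonium ion in an SN2 step with inversion (R carbinol to S ether, the C2 configuration of the target), toluene and the electron-withdrawing 4′-O-carbonate holding back benzylic ionisation and the weakly acidic amide α-hydrogens holding back elimination.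

Step 8
Reactants: 14 (S)-3-aryl-3-aryloxy Weinreb amide with iodine at C4a
Product: 17 (2S)-4′-O-Boc-5,7-bis-O-MOM-8-prenylhomoeriodictyol (protected flavanone), via arylmagnesium chloride 15 (not isolated), via chelated tetrahedral adduct 16 (not isolated)
Conditions: i-PrMgCl·LiCl (1.15 equiv, dropwise), THF, −40 → −20 °C; poured into cold aq NH4Cl
Reagents that add atoms: none
Why: i-PrMgCl·LiCl exchanges the iodine at C4a, and the equilibrium lies on the side of 15 because the sp2 carbanion is stabilised inductively and by chelation from the two flanking oxygens (O1 and the C5 OMOM group). The arylmagnesium then adds to the tethered amide carbonyl in a 6-exo-trig closure (ring atoms C4a, C4, C3, C2, O1, C8a), which forms C4–C4a and ring C and gives the five-membered magnesium chelate 16, a species that neither collapses nor accepts a second nucleophile before the quench. The closest known reaction type is the Parham cyclisation of ortho-halophenyl ethers of 3-hydroxy Weinreb amides to 2-substituted chroman-4-ones, run here with magnesium in place of lithium so that the aryl anion is too weakly basic to abstract C2–H or C3–H. No stereocentre is created in 17, and C2 is carried through as S because the ketone is released only under near-neutral aqueous conditions, where retro-oxa-Michael opening does not occur. The step needs exchange to be faster than deprotonation at C3 (which would expel the aryloxide), than addition of i-PrMgCl to the amide and than attack on the aryl carbonate, and this is secured by the doubly oxygen-flanked iodide, the low kinetic basicity of the reagent at −40 °C, the shielding by the tert-butyl group and the intramolecular nature of the acylation. Site selectivity for the 8-prenyl isomer is fixed by the position of the iodine.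

Step 9
Reactants: 17 (2S)-4′-O-Boc-5,7-bis-O-MOM-8-prenylhomoeriodictyol
Product: 18 (2S)-5,7-dihydroxy-2-(4-hydroxy-3-methoxyphenyl)-8-(3-methylbut-2-en-1-yl)chroman-4-one (target)
Conditions: HCl (1.25 M in MeOH), 0 → 40 °C; pH 6 phosphate buffer work-up
Reagents that add atoms: none
Why: Acid-catalysed acetal exchange of both MOM ethers with methanol and acid fragmentation of the tert-butyl carbonate proceed together under the dilute methanolic HCl conditions commonly used to unmask prenylated polyphenols without hydrating the prenyl group or cyclising it onto the 7-hydroxyl, methanol traps cationic fragments, and the absence of base avoids ring opening to the chalcone and thus racemisation at C2.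

**Compound list**
1 | vanillic acid | COc1cc(C(=O)O)ccc1O | starting material
2 | 4-[(tert-butoxycarbonyl)oxy]-3-methoxybenzoic acid | COc1cc(C(=O)O)ccc1OC(=O)OC(C)(C)C | intermediate
3 | N-methoxy-N-methylacetamide | CC(=O)N(C)OC | starting material
4 | 1-{4-[(tert-butoxycarbonyl)oxy]-3-methoxybenzoyl}imidazole (acyl imidazolide, not isolated) | COc1cc(C(=O)n2ccnc2)ccc1OC(=O)OC(C)(C)C | intermediate
5 | tert-butyl 2-methoxy-4-{3-[methoxy(methyl)amino]-3-oxopropanoyl}phenyl carbonate | CON(C)C(=O)CC(=O)c1ccc(OC(=O)OC(C)(C)C)c(OC)c1 | intermediate
6 | tert-butyl 4-{(1R)-1-hydroxy-3-[methoxy(methyl)amino]-3-oxopropyl}-2-methoxyphenyl carbonate | CON(C)C(=O)C[C@H](c1ccc(OC(=O)OC(C)(C)C)c(OC)c1)O | intermediate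
7 | phloroglucinol | Oc1cc(O)cc(O)c1 | starting material
8 | 3,5-bis(methoxymethoxy)phenol | COCOc1cc(O)cc(OCOC)c1 | intermediate
9 | 2-iodo-3,5-bis(methoxymethoxy)phenol | COCOc1cc(O)c(I)c(OCOC)c1 | intermediate
10 | prenyl bromide | CC(C)=CCBr | starting material
11 | sodium 2-iodo-3,5-bis(methoxymethoxy)phenoxide (not isolated) | [Na+].[O-]c1cc(OCOC)cc(OCOC)c1I | intermediate
12 | 2-iodo-3,5-bis(methoxymethoxy)-6-(3-methylbut-2-en-1-yl)phenol | Oc1c(I)c(OCOC)cc(OCOC)c1CC=C(C)C | intermediate
13 | (R)-alkoxytriphenylphosphonium ion of 6 paired with the phenoxide of 12 (not isolated) | CON(C)C(=O)C[C@H](c1ccc(OC(=O)OC(C)(C)C)c(OC)c1)O[P+](c1ccccc1)(c1ccccc1)c1ccccc1.[O-]c1c(I)c(OCOC)cc(OCOC)c1CC=C(C)C | intermediate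
14 | (S)-3-aryl-3-aryloxy Weinreb amide, iodine at C4a, 4′-O-Boc | CON(C)C(=O)C[C@@H](c1ccc(OC(=O)OC(C)(C)C)c(OC)c1)Oc1c(I)c(OCOC)cc(OCOC)c1CC=C(C)C | intermediate
15 | arylmagnesium chloride from 14, magnesium at C4a (not isolated) | CON(C)C(=O)C[C@@H](c1ccc(OC(=O)OC(C)(C)C)c(OC)c1)Oc1c([Mg]Cl)c(OCOC)cc(OCOC)c1CC=C(C)C | intermediate
16 | ring-closed C4 hemiaminal magnesium alkoxide, C4 configuration undefined (not isolated) | CON(C)C1(O[Mg]Cl)C[C@@H](c2ccc(OC(=O)OC(C)(C)C)c(OC)c2)Oc2c(CC=C(C)C)c(OCOC)cc(OCOC)c21 | intermediate
17 | (2S)-4′-O-Boc-5,7-bis-O-MOM-8-prenylhomoeriodictyol | CC(C)(C)OC(=O)Oc1ccc([C@@H]2CC(=O)c3c(OCOC)cc(OCOC)c(CC=C(C)C)c3O2)cc1OC | intermediate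
18 | (2S)-5,7-dihydroxy-2-(4-hydroxy-3-methoxyphenyl)-8-(3-methylbut-2-en-1-yl)chroman-4-one | COc1cc([C@@H]2CC(=O)c3c(O)cc(O)c(CC=C(C)C)c3O2)ccc1O | target

**Step count**
- Total step count: 9.
- Longest linear sequence: 6 steps. This holds for steps 4, 5, 6, 7, 8, 9 from phloroglucinol and equally for steps 1, 2, 3, 7, 8, 9 from vanillic acid.

**Steps most likely to fail**

Step 8.
- Risk: the iodine–magnesium exchange on the very electron-rich ring A may be too slow at the temperature at which the substrate is safe. Addition of the reagent to the amide or the carbonate could then take over, or deprotonation at C3 followed by expulsion of the aryloxide.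
- Fallback (sets out from 14, returns at 17): the Weinreb amide of 14 is reduced with i-Bu2AlH (toluene, −78 °C) to the (S)-3-aryl-3-aryloxypropanal F1. The same C4–C4a bond is then made under non-basic conditions by an intramolecular Nozaki–Hiyama–Kishi reaction (CrCl2, catalytic NiCl2, DMF, rt). This should give the (2S)-flavan-4-ol F2 as a mixture of C4 epimers. Oxidation with Dess–Martin periodinane (NaHCO3, CH2Cl2) removes the C4 stereocentre and gives 17.

Step 7.
- Risk: attack of the di-ortho-substituted phenoxide on the secondary benzylic alkoxyphosphonium ion may be slower than elimination across C2–C3. Partial ionisation may also erode the enantiopurity.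
- Fallback (sets out from 6, returns at 14): C4 is carried through the etherification at the alcohol oxidation level, where C3–H is not acidic.
  - 6 is reduced with i-Bu2AlH (THF, −78 °C) to the (R)-3-aryl-3-hydroxypropanal F3. This is reduced without purification with NaBH4 (MeOH, 0 °C) to the (R)-1-arylpropane-1,3-diol F4.
  - TBSCl/imidazole silylates the primary hydroxyl selectively to the (R)-3-silyloxy carbinol F5.
  - Mitsunobu reaction with 12 (PPh3, DIAD, toluene), a reaction type well established for 1-aryl-3-substituted propan-1-ols, gives with inversion the (S)-silyloxypropyl aryl ether F6.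
  - HF·pyridine (THF, 0 °C) frees the (S)-primary alcohol F7.
  - TEMPO/PhI(OAc)2 in MeCN–H2O oxidises it to the (S)-3-aryl-3-aryloxypropanoic acid F8.
  - EDC·HCl, MeNHOMe·HCl and N-methylmorpholine (CH2Cl2) give 14.

Step 6.
- Risk: O-alkylation, C-alkylation para to the phenoxide oxygen or double alkylation may compete with the wanted ortho-C-alkylation.
- Fallback (sets out from 9, returns at 12): the prenyl group is delivered by a sigmatropic shift instead of by direct alkylation.
  - O-Alkylation of 9 with 3-chloro-3-methylbut-1-yne (catalytic CuCl2, DBU, MeCN, 0 °C) gives the 1,1-dimethylpropargyl aryl ether F9.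
  - Semihydrogenation (H2, Pd/CaCO3 poisoned with Pb(OAc)2, quinoline, EtOAc) gives the 1,1-dimethylallyl aryl ether F10.
  - Heating (N,N-diethylaniline, about 120 °C) triggers an aromatic Claisen rearrangement. Its [3,3] shift can end productively only at the free ortho carbon, and it turns the reverse-prenyl ether into the linear prenyl group of 12.

**Further compounds**
F1 | step 8 | (S)-3-aryl-3-aryloxypropanal (aldehyde from 14) | O=CC[C@@H](c1ccc(OC(=O)OC(C)(C)C)c(OC)c1)Oc1c(I)c(OCOC)cc(OCOC)c1CC=C(C)C
F2 | step 8 | (2S)-4′-O-Boc-5,7-bis-O-MOM-8-prenylflavan-4-ol, C4 epimers | CC(C)(C)OC(=O)Oc1ccc([C@@H]2CC(O)c3c(OCOC)cc(OCOC)c(CC=C(C)C)c3O2)cc1OC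
F3 | step 7 | (R)-3-aryl-3-hydroxypropanal | O=CC[C@H](c1ccc(OC(=O)OC(C)(C)C)c(OC)c1)O
F4 | step 7 | (R)-1-arylpropane-1,3-diol | OCC[C@H](c1ccc(OC(=O)OC(C)(C)C)c(OC)c1)O
F5 | step 7 | (R)-1-aryl-3-(tert-butyldimethylsilyloxy)propan-1-ol | CC(C)(C)[Si](C)(C)OCC[C@H](c1ccc(OC(=O)OC(C)(C)C)c(OC)c1)O
F6 | step 7 | (S)-1-aryl-3-(tert-butyldimethylsilyloxy)propyl aryl ether | CC(C)(C)[Si](C)(C)OCC[C@@H](c1ccc(OC(=O)OC(C)(C)C)c(OC)c1)Oc1c(I)c(OCOC)cc(OCOC)c1CC=C(C)C
F7 | step 7 | (S)-3-aryl-3-aryloxypropan-1-ol | OCC[C@@H](c1ccc(OC(=O)OC(C)(C)C)c(OC)c1)Oc1c(I)c(OCOC)cc(OCOC)c1CC=C(C)C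
F8 | step 7 | (S)-3-aryl-3-aryloxypropanoic acid | OC(=O)C[C@@H](c1ccc(OC(=O)OC(C)(C)C)c(OC)c1)Oc1c(I)c(OCOC)cc(OCOC)c1CC=C(C)C
F9 | step 6 | 2-iodo-3,5-bis(methoxymethoxy)phenyl 1,1-dimethylpropargyl ether | C#CC(C)(C)Oc1cc(OCOC)cc(OCOC)c1I
F10 | step 6 | 2-iodo-3,5-bis(methoxymethoxy)phenyl 1,1-dimethylallyl ether | C=CC(C)(C)Oc1cc(OCOC)cc(OCOC)c1I
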